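Ring C (the central benzene) is bounded by the C2=C3 bond of furan ring D and by the enol-ether C=C of dioxin ring B, so only its CH–C(OH) pair has to be added. The route rests on the bond between that C(OH) carbon and the dioxin CH carbon. Irradiation of a 2-diazoacetylbenzofuran (rings D and E) that carries a 1,4-benzodioxin-2-yl group (rings A and B) at C3 triggers a Wolff rearrangement; the resulting ketene closes ring C by 6π electrocyclisation and tautomerises to the ring-C phenol in the same operation. The eight other phenols travel as methyl ethers and are freed at the end.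

Key step: step 17

Remark on the chemistry: the structures of the diazoketone (36) and of its ring-closed phenol (39) were checked against the target and needed no correction. A free catechol would close ring B in both orientations, so one of the two ring-B oxygens is carried as a formyl group (a latent phenol) until ring A has been attached through the other. Ring A is the aryloxy-bearing benzene of the dibenzodioxin and ring E the outer benzene of the dibenzofuran.

Step 1
Reactants: 1 2-hydroxy-4,6-dimethoxybenzaldehyde; 2 benzyl bromide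
Product: 3 2-(benzyloxy)-4,6-dimethoxybenzaldehyde
Conditions: K2CO3, DMF, 60 °C
Reagents that add atoms: benzyl bromide, BrCc1ccccc1
Why: Williamson ether synthesis on the phenoxide masks the oxygen that must later be the free phenol directing the formylation.

Step 2
Reactants: 3 2-(benzyloxy)-4,6-dimethoxybenzaldehyde; 4 3-chloroperoxybenzoic acid (mCPBA)
Product: 6 2-(benzyloxy)-4,6-dimethoxyphenol, via aryl formate 5 (not isolated)
Conditions: mCPBA, CH2Cl2, 0 °C to rt; NaHCO3 wash; then Et3N (cat.), MeOH, rt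
Reagents that add atoms: mCPBA, OOC(=O)c1cccc(Cl)c1
Why: Baeyer–Villiger (Dakin-type) oxidation in which the electron-rich trialkoxyaryl group migrates in preference to hydrogen, followed by methanolysis of the formate.

Step 3
Reactants: 6 2-(benzyloxy)-4,6-dimethoxyphenol; 7 1-iodo-3,5-dimethoxybenzene
Product: 8 1-(benzyloxy)-2-(3,5-dimethoxyphenoxy)-3,5-dimethoxybenzene
Conditions: CuI (10 mol %), picolinic acid (20 mol %), K3PO4, DMSO, 90 °C, argon
Reagents that add atoms: 1-iodo-3,5-dimethoxybenzene, COc1cc(I)cc(OC)c1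
Why: Ullmann-type copper-catalysed O-arylation, which with picolinic acid tolerates di-ortho-substituted phenols and, being run without oxidant, spares this easily oxidised phenol.

Step 4
Reactants: 8 1-(benzyloxy)-2-(3,5-dimethoxyphenoxy)-3,5-dimethoxybenzene
Product: 9 2-(3,5-dimethoxyphenoxy)-3,5-dimethoxyphenol
Conditions: H2 (1 atm), Pd/C, EtOAc/MeOH, rt
Reagents that add atoms: none
Why: Hydrogenolysis of the benzyl ether should leave the diaryl ether and the methyl ethers untouched.

Step 5
Reactants: 9 2-(3,5-dimethoxyphenoxy)-3,5-dimethoxyphenol; 10 paraformaldehyde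
Product: 11 3-(3,5-dimethoxyphenoxy)-2-hydroxy-4,6-dimethoxybenzaldehyde
Conditions: (CH2O)n, MgCl2, Et3N, MeCN, reflux; aq. HCl work-up
Reagents that add atoms: paraformaldehyde (as formaldehyde), C=O
Why: Magnesium-mediated ortho-formylation (Casnati–Skattebøl), in which the magnesium phenoxide delivers formaldehyde only to the single free ortho position, so the other electron-rich sites are not touched.

Step 6
Reactants: 11 3-(3,5-dimethoxyphenoxy)-2-hydroxy-4,6-dimethoxybenzaldehyde; 12 methyl bromoacetate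
Product: 13 methyl 2-[2-(3,5-dimethoxyphenoxy)-6-formyl-3,5-dimethoxyphenoxy]acetate
Conditions: BrCH2CO2Me, K2CO3, acetone, 40 °C
Reagents that add atoms: methyl bromoacetate, COC(=O)CBr
Why: Williamson alkylation of the salicylaldehyde phenoxide under weak base, at a temperature below that needed for aldol closure to a 3-unsubstituted benzofuran.

Step 7
Reactants: 13 methyl 2-[2-(3,5-dimethoxyphenoxy)-6-formyl-3,5-dimethoxyphenoxy]acetate; 14 sodium chlorite
Product: 15 3-(3,5-dimethoxyphenoxy)-4,6-dimethoxy-2-(2-methoxy-2-oxoethoxy)benzoic acid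
Conditions: NaClO2, NaH2PO4, 2-methyl-2-butene, t-BuOH/THF/H2O, 0 °C to rt
Reagents that add atoms: sodium chlorite, [Na+].[O-]Cl=O
Why: Pinnick oxidation converts the aldehyde to the acid without touching ester or ethers, and the alkene scavenger removes HOCl before it can chlorinate the electron-rich rings.

Step 8
Reactants: 15 3-(3,5-dimethoxyphenoxy)-4,6-dimethoxy-2-(2-methoxy-2-oxoethoxy)benzoic acid; 16 trimethylsilyldiazomethane
Product: 18 methyl 7-(3,5-dimethoxyphenoxy)-3-hydroxy-4,6-dimethoxy-1-benzofuran-2-carboxylate, via dimethyl diester 17 (not isolated)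
Conditions: TMSCHN2, toluene/MeOH, 0 °C, evaporate; then t-BuOK, THF, 0 °C to rt; aq. HCl work-up
Reagents that add atoms: none
Why: Esterification followed by Dieckmann condensation of the aryloxyacetate enolate onto the benzoate should give the enolised 3-oxobenzofuran ester, the methyl group put on in the first stage leaving again as methanol.

Step 9
Reactants: 18 methyl 7-(3,5-dimethoxyphenoxy)-3-hydroxy-4,6-dimethoxy-1-benzofuran-2-carboxylate; 19 trifluoromethanesulfonic anhydride
Product: 20 methyl 7-(3,5-dimethoxyphenoxy)-4,6-dimethoxy-3-{[(trifluoromethyl)sulfonyl]oxy}-1-benzofuran-2-carboxylate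
Conditions: Tf2O, pyridine, CH2Cl2, −78 to 0 °C
Reagents that add atoms: trifluoromethanesulfonic anhydride, O=S(=O)(OS(=O)(=O)C(F)(F)F)C(F)(F)F
Why: O-Sulfonylation of the enol of the β-keto ester gives the heteroaryl triflate needed for cross-coupling.

Step 10
Reactants: 20 the benzofuran-3-yl triflate; 21 tributyl(1-ethoxyvinyl)stannane
Product: 22 methyl 7-(3,5-dimethoxyphenoxy)-3-(1-ethoxyethenyl)-4,6-dimethoxy-1-benzofuran-2-carboxylate
Conditions: Pd(PPh3)4 (5 mol %), LiCl, 1,4-dioxane, 90 °C; KF work-up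
Reagents that add atoms: tributyl(1-ethoxyvinyl)stannane, C=C(OCC)[Sn](CCCC)(CCCC)CCCC
Why: Stille coupling of an electron-poor heteroaryl triflate with an α-alkoxyvinyl stannane, LiCl assisting the transmetalation.

Step 11
Reactants: 22 the 3-(1-ethoxyethenyl)benzofuran ester; 23 N-bromosuccinimide; 24 water
Product: 25 methyl 3-(2-bromoacetyl)-7-(3,5-dimethoxyphenoxy)-4,6-dimethoxy-1-benzofuran-2-carboxylate
Conditions: NBS (1.0 equiv), THF/H2O, 0 °C
Reagents that add atoms: N-bromosuccinimide, O=C1CCC(=O)N1Br; water, O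
Why: Electrophilic bromination of the enol ether, by far the most nucleophilic site, followed by hydrolysis of the bromo oxocarbenium ion should give the α-bromoketone directly.

Step 12
Reactants: 25 methyl 3-(2-bromoacetyl)-7-(3,5-dimethoxyphenoxy)-4,6-dimethoxy-1-benzofuran-2-carboxylate; 11 3-(3,5-dimethoxyphenoxy)-2-hydroxy-4,6-dimethoxybenzaldehyde
Product: 26 methyl 7-(3,5-dimethoxyphenoxy)-3-{2-[2-(3,5-dimethoxyphenoxy)-6-formyl-3,5-dimethoxyphenoxy]acetyl}-4,6-dimethoxy-1-benzofuran-2-carboxylate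
Conditions: K2CO3 (1.1 equiv), acetone, 0 °C to rt
Reagents that add atoms: 3-(3,5-dimethoxyphenoxy)-2-hydroxy-4,6-dimethoxybenzaldehyde, COc1cc(OC)c(C=O)c(O)c1Oc1cc(OC)cc(OC)c1
Why: Williamson alkylation by a reactive phenacyl-type bromide; only the oxygen next to the aryloxy group is a free phenol, so ring A is attached in one orientation, and the weak base at low temperature suppresses aldol (Rap–Stoermer) closure onto the hindered aldehyde.

Step 13
Reactants: 26 the keto aldehyde ether; 4 3-chloroperoxybenzoic acid (mCPBA)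
Product: 29 methyl 7-(3,5-dimethoxyphenoxy)-3-[5-(3,5-dimethoxyphenoxy)-2-hydroxy-6,8-dimethoxy-2,3-dihydro-1,4-benzodioxin-2-yl]-4,6-dimethoxy-1-benzofuran-2-carboxylate (racemic cyclic hemiketal), via aryl formate 27 (not isolated), via open hydroxy ketone 28 (not isolated)
Conditions: mCPBA (1.1 equiv), CH2Cl2, 0 °C; NaHCO3 wash; then Et3N (cat.), MeOH, rt
Reagents that add atoms: mCPBA, OOC(=O)c1cccc(Cl)c1
Why: Dakin-type Baeyer–Villiger oxidation of the very electron-rich aldehyde should be far faster than oxidation of the hindered aryl ketone, and the phenol freed by methanolysis adds to the ketone to close ring B as a six-membered hemiketal whose new stereocentre is racemic and is removed in step 14.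

Step 14
Reactants: 29 the cyclic hemiketal
Product: 30 methyl 7-(3,5-dimethoxyphenoxy)-3-[5-(3,5-dimethoxyphenoxy)-6,8-dimethoxy-1,4-benzodioxin-2-yl]-4,6-dimethoxy-1-benzofuran-2-carboxylate
Conditions: TsOH (cat.), toluene, molecular sieves, 80 °C
Reagents that add atoms: none
Why: Acid-catalysed dehydration of the hemiketal through an oxocarbenium ion (E1 elimination) gives the aryl-conjugated 1,4-benzodioxin.

Step 15
Reactants: 30 the benzodioxinyl benzofuran methyl ester; 31 lithium hydroxide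
Product: 32 7-(3,5-dimethoxyphenoxy)-3-[5-(3,5-dimethoxyphenoxy)-6,8-dimethoxy-1,4-benzodioxin-2-yl]-4,6-dimethoxy-1-benzofuran-2-carboxylic acid
Conditions: LiOH, THF/MeOH/H2O, rt; then 1 M HCl to pH 4, 0 °C
Reagents that add atoms: lithium hydroxide, [Li+].[OH-]
Why: Saponification of the ester; the enol ether and aryl ethers are stable to base, and the acid is released cold at pH 4 to protect the benzodioxin.

Step 16
Reactants: 32 the benzofuran-2-carboxylic acid; 33 1-chloro-N,N,2-trimethylprop-1-en-1-amine; 34 diazomethane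
Product: 36 2-diazo-1-{7-(3,5-dimethoxyphenoxy)-3-[5-(3,5-dimethoxyphenoxy)-6,8-dimethoxy-1,4-benzodioxin-2-yl]-4,6-dimethoxy-1-benzofuran-2-yl}ethan-1-one, via acid chloride 35 (not isolated)
Conditions: 1-chloro-N,N,2-trimethylprop-1-en-1-amine (1.05 equiv), CH2Cl2, 0 °C to rt; then CH2N2, Et3N, Et2O/CH2Cl2, 0 °C
Reagents that add atoms: diazomethane, C=[N+]=[N-]
Why: The α-chloroenamine makes the acid chloride without releasing HCl, which protects the enol ether, and acylation of diazomethane with Et3N as the HCl trap (first stage of the Arndt–Eistert sequence) gives the diazoketone.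

Step 17
Reactants: 36 the 2-diazoacetyl-3-(1,4-benzodioxin-2-yl)benzofuran
Product: 39 phlorofucofuroeckol A octamethyl ether with the ring-C hydroxyl free, via heteroarylketene 37 (not isolated), via cyclohexadienone 38 (not isolated)
Conditions: hν (365 nm LED), dry degassed toluene, 0.003 M, rt; then 80 °C, 1 h, dark
Reagents that add atoms: none
Why: Excitation of the s-cis diazoketone expels N2 with a concerted 1,2-shift of the benzofuran-2-yl group (Wolff rearrangement) to give ketene 37, whose C=C bond, the furan C2=C3 bond and the dioxin C2=C3 bond make up a hexatriene held cis at its centre by the furan ring. Thermal disrotatory 6π electrocyclisation joins the electrophilic ketene carbon to the nucleophilic dioxin C3–H carbon and so closes six-membered ring C, and dienone 38 enolises at once because this restores the furan and makes ring C aromatic. The closest known reaction type is the photo-Wolff generation of aryl- and dienylketenes followed by electrocyclisation to phenols, the closing stage of the Danheiser benzannulation. No stereocentre remains, since the sp3 carbon of 38 forms as a racemate and is flattened by the tautomerisation. The step needs the Wolff shift to beat carbene addition to the enol ether and ring closure to beat bimolecular ketene reactions, which direct metal-free photolysis, a dry non-nucleophilic solvent and high dilution should secure. Regiochemistry is fixed by connectivity, because the dioxin CH is the only triene terminus next to the ketene.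

Step 18
Reactants: 39 the octamethyl ether
Product: 40 phlorofucofuroeckol A
Conditions: BBr3 (excess), CH2Cl2, −78 °C to rt, argon; then MeOH, H2O
Reagents that add atoms: none
Why: Lewis-acid cleavage of aryl methyl ethers, in which bromide attacks the methyl group of the boron-complexed ether, while the diaryl ether, dibenzodioxin and dibenzofuran C–O bonds carry no sp3 carbon and should survive.

Compound list

1 | 2-hydroxy-4,6-dimethoxybenzaldehyde | COc1cc(O)c(C=O)c(OC)c1 | starting material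
2 | benzyl bromide | BrCc1ccccc1 | starting material
3 | 2-(benzyloxy)-4,6-dimethoxybenzaldehyde | COc1cc(OCc2ccccc2)c(C=O)c(OC)c1 | intermediate
4 | 3-chloroperoxybenzoic acid (mCPBA) | OOC(=O)c1cccc(Cl)c1 | starting material
5 | 2-(benzyloxy)-4,6-dimethoxyphenyl formate | COc1cc(OCc2ccccc2)c(OC=O)c(OC)c1 | intermediate
6 | 2-(benzyloxy)-4,6-dimethoxyphenol | COc1cc(OCc2ccccc2)c(O)c(OC)c1 | intermediate
7 | 1-iodo-3,5-dimethoxybenzene | COc1cc(I)cc(OC)c1 | starting material
8 | 1-(benzyloxy)-2-(3,5-dimethoxyphenoxy)-3,5-dimethoxybenzene | COc1cc(OCc2ccccc2)c(Oc2cc(OC)cc(OC)c2)c(OC)c1 | intermediate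
9 | 2-(3,5-dimethoxyphenoxy)-3,5-dimethoxyphenol | COc1cc(O)c(Oc2cc(OC)cc(OC)c2)c(OC)c1 | intermediate
10 | paraformaldehyde (formaldehyde source) | C=O | starting material
11 | 3-(3,5-dimethoxyphenoxy)-2-hydroxy-4,6-dimethoxybenzaldehyde | COc1cc(OC)c(C=O)c(O)c1Oc1cc(OC)cc(OC)c1 | intermediate
12 | methyl bromoacetate | COC(=O)CBr | starting material
13 | methyl 2-[2-(3,5-dimethoxyphenoxy)-6-formyl-3,5-dimethoxyphenoxy]acetate | COC(=O)COc1c(C=O)c(OC)cc(OC)c1Oc1cc(OC)cc(OC)c1 | intermediate
14 | sodium chlorite | [Na+].[O-]Cl=O | starting material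
15 | 3-(3,5-dimethoxyphenoxy)-4,6-dimethoxy-2-(2-methoxy-2-oxoethoxy)benzoic acid | COC(=O)COc1c(C(=O)O)c(OC)cc(OC)c1Oc1cc(OC)cc(OC)c1 | intermediate
16 | trimethylsilyldiazomethane | C[Si](C)(C)C=[N+]=[N-] | starting material
17 | methyl 3-(3,5-dimethoxyphenoxy)-4,6-dimethoxy-2-(2-methoxy-2-oxoethoxy)benzoate | COC(=O)COc1c(C(=O)OC)c(OC)cc(OC)c1Oc1cc(OC)cc(OC)c1 | intermediate
18 | methyl 7-(3,5-dimethoxyphenoxy)-3-hydroxy-4,6-dimethoxy-1-benzofuran-2-carboxylate | COC(=O)c1oc2c(Oc3cc(OC)cc(OC)c3)c(OC)cc(OC)c2c1O | intermediate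
19 | trifluoromethanesulfonic anhydride | O=S(=O)(OS(=O)(=O)C(F)(F)F)C(F)(F)F | starting material
20 | methyl 7-(3,5-dimethoxyphenoxy)-4,6-dimethoxy-3-{[(trifluoromethyl)sulfonyl]oxy}-1-benzofuran-2-carboxylate | COC(=O)c1oc2c(Oc3cc(OC)cc(OC)c3)c(OC)cc(OC)c2c1OS(=O)(=O)C(F)(F)F | intermediate
21 | tributyl(1-ethoxyvinyl)stannane | C=C(OCC)[Sn](CCCC)(CCCC)CCCC | starting material
22 | methyl 7-(3,5-dimethoxyphenoxy)-3-(1-ethoxyethenyl)-4,6-dimethoxy-1-benzofuran-2-carboxylate | COC(=O)c1oc2c(Oc3cc(OC)cc(OC)c3)c(OC)cc(OC)c2c1C(=C)OCC | intermediate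
23 | N-bromosuccinimide | O=C1CCC(=O)N1Br | starting material
24 | water | O | starting material
25 | methyl 3-(2-bromoacetyl)-7-(3,5-dimethoxyphenoxy)-4,6-dimethoxy-1-benzofuran-2-carboxylate | COC(=O)c1oc2c(Oc3cc(OC)cc(OC)c3)c(OC)cc(OC)c2c1C(=O)CBr | intermediate
26 | methyl 7-(3,5-dimethoxyphenoxy)-3-{2-[2-(3,5-dimethoxyphenoxy)-6-formyl-3,5-dimethoxyphenoxy]acetyl}-4,6-dimethoxy-1-benzofuran-2-carboxylate | COC(=O)c1oc2c(Oc3cc(OC)cc(OC)c3)c(OC)cc(OC)c2c1C(=O)COc1c(C=O)c(OC)cc(OC)c1Oc1cc(OC)cc(OC)c1 | intermediate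
27 | aryl formate of 26 (formyl group replaced by formyloxy) | COC(=O)c1oc2c(Oc3cc(OC)cc(OC)c3)c(OC)cc(OC)c2c1C(=O)COc1c(OC=O)c(OC)cc(OC)c1Oc1cc(OC)cc(OC)c1 | intermediate
28 | methyl 7-(3,5-dimethoxyphenoxy)-3-{2-[2-(3,5-dimethoxyphenoxy)-6-hydroxy-3,5-dimethoxyphenoxy]acetyl}-4,6-dimethoxy-1-benzofuran-2-carboxylate (open form of 29) | COC(=O)c1oc2c(Oc3cc(OC)cc(OC)c3)c(OC)cc(OC)c2c1C(=O)COc1c(O)c(OC)cc(OC)c1Oc1cc(OC)cc(OC)c1 | intermediate
29 | methyl 7-(3,5-dimethoxyphenoxy)-3-[5-(3,5-dimethoxyphenoxy)-2-hydroxy-6,8-dimethoxy-2,3-dihydro-1,4-benzodioxin-2-yl]-4,6-dimethoxy-1-benzofuran-2-carboxylate (racemic) | COC(=O)c1oc2c(Oc3cc(OC)cc(OC)c3)c(OC)cc(OC)c2c1C1(O)COc2c(O1)c(OC)cc(OC)c2Oc1cc(OC)cc(OC)c1 | intermediate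
30 | methyl 7-(3,5-dimethoxyphenoxy)-3-[5-(3,5-dimethoxyphenoxy)-6,8-dimethoxy-1,4-benzodioxin-2-yl]-4,6-dimethoxy-1-benzofuran-2-carboxylate | COC(=O)c1oc2c(Oc3cc(OC)cc(OC)c3)c(OC)cc(OC)c2c1C1=COc2c(O1)c(OC)cc(OC)c2Oc1cc(OC)cc(OC)c1 | intermediate
31 | lithium hydroxide | [Li+].[OH-] | starting material
32 | 7-(3,5-dimethoxyphenoxy)-3-[5-(3,5-dimethoxyphenoxy)-6,8-dimethoxy-1,4-benzodioxin-2-yl]-4,6-dimethoxy-1-benzofuran-2-carboxylic acid | OC(=O)c1oc2c(Oc3cc(OC)cc(OC)c3)c(OC)cc(OC)c2c1C1=COc2c(O1)c(OC)cc(OC)c2Oc1cc(OC)cc(OC)c1 | intermediate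
33 | 1-chloro-N,N,2-trimethylprop-1-en-1-amine | CC(C)=C(Cl)N(C)C | starting material
34 | diazomethane | C=[N+]=[N-] | starting material
35 | acid chloride of 32 | ClC(=O)c1oc2c(Oc3cc(OC)cc(OC)c3)c(OC)cc(OC)c2c1C1=COc2c(O1)c(OC)cc(OC)c2Oc1cc(OC)cc(OC)c1 | intermediate
36 | 2-diazo-1-{7-(3,5-dimethoxyphenoxy)-3-[5-(3,5-dimethoxyphenoxy)-6,8-dimethoxy-1,4-benzodioxin-2-yl]-4,6-dimethoxy-1-benzofuran-2-yl}ethan-1-one | COc1cc(OC)cc(Oc2c(OC)cc(OC)c3c2OC=C(O3)c2c(C(=O)C=[N+]=[N-])oc4c(Oc5cc(OC)cc(OC)c5)c(OC)cc(OC)c24)c1 | intermediate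
37 | {7-(3,5-dimethoxyphenoxy)-3-[5-(3,5-dimethoxyphenoxy)-6,8-dimethoxy-1,4-benzodioxin-2-yl]-4,6-dimethoxy-1-benzofuran-2-yl}ketene | O=C=Cc1oc2c(Oc3cc(OC)cc(OC)c3)c(OC)cc(OC)c2c1C1=COc2c(O1)c(OC)cc(OC)c2Oc1cc(OC)cc(OC)c1 | intermediate
38 | ring-C cyclohexa-2,4-dienone (keto tautomer of 39, sp3 CH next to the carbonyl, racemic) | O=C1C=C2Oc3c(Oc4cc(OC)cc(OC)c4)c(OC)cc(OC)c3C2=C2Oc3c(OC)cc(OC)c(Oc4cc(OC)cc(OC)c4)c3OC12 | intermediate
39 | phlorofucofuroeckol A octamethyl ether, ring-C hydroxyl free | COc1cc(OC)cc(Oc2c(OC)cc(OC)c3c2Oc2c(O)cc4oc5c(Oc6cc(OC)cc(OC)c6)c(OC)cc(OC)c5c4c2O3)c1 | intermediate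
40 | phlorofucofuroeckol A | Oc1cc(O)cc(Oc2c(O)cc(O)c3c2Oc2c(O)cc4oc5c(Oc6cc(O)cc(O)c6)c(O)cc(O)c5c4c2O3)c1 | target

Total step count: 18. Longest linear sequence: 18 steps (1 to 40; aldehyde 11 is made once and used in steps 6 and 12).

Steps most likely to fail

Step 17. After loss of nitrogen the reactive centre may add to the neighbouring enol ether as a carbene, the ketene may be consumed bimolecularly (dimerisation, acylation of the phenol already formed), or the benzodioxin may undergo secondary photoreactions before ring closure. The fallback sets out from diazoketone 36 and avoids light. Silver-benzoate-promoted Wolff rearrangement in the dark (PhCO2Ag, Et3N, MeOH, rt; classical Arndt–Eistert homologation) should trap the ketene at once as the homologous methyl benzofuran-2-ylacetate F1. Saponification (LiOH, THF/H2O; pH 4) should give the benzofuran-2-ylacetic acid F2. The α-chloroenamine 33 converts it to the arylacetyl chloride F3, which is not isolated. Et3N in dilute toluene at 60 °C then closes ring C thermally, either by dehydrochlorination to ketene 37 or by direct C-acylation of the enol-ether carbon; both channels end, after enolisation, at compound 39, where the route is rejoined.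

Step 18. Cleavage of the eight methyl ethers may stop part-way, and the nonaphenol may be lost by air oxidation during isolation. The fallback sets out from 39. A pyridinium chloride melt (190 °C, argon) cleaves the ethers by chloride attack on the methyl groups. The crude phenol is not purified but acetylated (Ac2O, pyridine) to phlorofucofuroeckol A nonaacetate F4, which is stable and can be chromatographed; fractions that still carry methyl groups are separated and resubmitted. Deacetylation with degassed HCl in MeOH at rt should then return the route at compound 40.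

Step 13. The peracid may attack the aryl ketone or the electron-rich rings instead of only the formyl group, and the liberated electron-rich phenol may be oxidised before it is captured as the hemiketal. The fallback sets out from aldehyde 11 and carries out the oxidation before the benzofuran is attached. Benzylation (BnBr, K2CO3, DMF) gives 2-(benzyloxy)-3-(3,5-dimethoxyphenoxy)-4,6-dimethoxybenzaldehyde F5. mCPBA gives the corresponding aryl formate F6, which is methanolysed without isolation to 2-(benzyloxy)-3-(3,5-dimethoxyphenoxy)-4,6-dimethoxyphenol F7. Protection (MOMCl, i-Pr2NEt, CH2Cl2) gives the methoxymethyl ether F8, and hydrogenolysis (H2, Pd/C) gives 2-(3,5-dimethoxyphenoxy)-3,5-dimethoxy-6-(methoxymethoxy)phenol F9, a catechol with only the required oxygen free. Alkylation with bromoketone 25 (K2CO3, acetone) gives the MOM-protected aryloxy ketone F10. HCl in MeOH at rt removes the MOM group and the phenol closes, through 28, to hemiketal 29, where the route is rejoined.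

Further compounds

F1 | step 17 | methyl 2-{7-(3,5-dimethoxyphenoxy)-3-[5-(3,5-dimethoxyphenoxy)-6,8-dimethoxy-1,4-benzodioxin-2-yl]-4,6-dimethoxy-1-benzofuran-2-yl}acetate | COC(=O)Cc1oc2c(Oc3cc(OC)cc(OC)c3)c(OC)cc(OC)c2c1C1=COc2c(O1)c(OC)cc(OC)c2Oc1cc(OC)cc(OC)c1
F2 | step 17 | 2-{7-(3,5-dimethoxyphenoxy)-3-[5-(3,5-dimethoxyphenoxy)-6,8-dimethoxy-1,4-benzodioxin-2-yl]-4,6-dimethoxy-1-benzofuran-2-yl}acetic acid | OC(=O)Cc1oc2c(Oc3cc(OC)cc(OC)c3)c(OC)cc(OC)c2c1C1=COc2c(O1)c(OC)cc(OC)c2Oc1cc(OC)cc(OC)c1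
F3 | step 17 | acid chloride of F2 | ClC(=O)Cc1oc2c(Oc3cc(OC)cc(OC)c3)c(OC)cc(OC)c2c1C1=COc2c(O1)c(OC)cc(OC)c2Oc1cc(OC)cc(OC)c1
F4 | step 18 | phlorofucofuroeckol A nonaacetate | CC(=O)Oc1cc(OC(C)=O)cc(Oc2c(OC(C)=O)cc(OC(C)=O)c3c2Oc2c(OC(C)=O)cc4oc5c(Oc6cc(OC(C)=O)cc(OC(C)=O)c6)c(OC(C)=O)cc(OC(C)=O)c5c4c2O3)c1
F5 | step 13 | 2-(benzyloxy)-3-(3,5-dimethoxyphenoxy)-4,6-dimethoxybenzaldehyde | COc1cc(OC)c(C=O)c(OCc2ccccc2)c1Oc1cc(OC)cc(OC)c1
F6 | step 13 | 2-(benzyloxy)-3-(3,5-dimethoxyphenoxy)-4,6-dimethoxyphenyl formate | COc1cc(OC)c(OC=O)c(OCc2ccccc2)c1Oc1cc(OC)cc(OC)c1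
F7 | step 13 | 2-(benzyloxy)-3-(3,5-dimethoxyphenoxy)-4,6-dimethoxyphenol | COc1cc(OC)c(O)c(OCc2ccccc2)c1Oc1cc(OC)cc(OC)c1
F8 | step 13 | 1-(benzyloxy)-2-(3,5-dimethoxyphenoxy)-3,5-dimethoxy-6-(methoxymethoxy)benzene | COCOc1c(OC)cc(OC)c(Oc2cc(OC)cc(OC)c2)c1OCc1ccccc1
F9 | step 13 | 2-(3,5-dimethoxyphenoxy)-3,5-dimethoxy-6-(methoxymethoxy)phenol | COCOc1c(OC)cc(OC)c(Oc2cc(OC)cc(OC)c2)c1O
F10 | step 13 | methyl 7-(3,5-dimethoxyphenoxy)-3-{2-[2-(3,5-dimethoxyphenoxy)-3,5-dimethoxy-6-(methoxymethoxy)phenoxy]acetyl}-4,6-dimethoxy-1-benzofuran-2-carboxylate | COC(=O)c1oc2c(Oc3cc(OC)cc(OC)c3)c(OC)cc(OC)c2c1C(=O)COc1c(OCOC)c(OC)cc(OC)c1Oc1cc(OC)cc(OC)c1
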